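A direct plan would make the C2-symmetric diol A1 by twofold auxiliary alkylation of 3-iodo-2-(iodomethyl)propene, then monotosylate it and couple it with a copper-catalysed Grignard reaction to give alkenol A2.
It would then add O2 to the 1,1-disubstituted alkene of A2 by cobalt-mediated hydroperoxysilylation, oxidise to the aldehyde and close the ring as the methyl peroxyacetal A3.
It would finish by peroxycarbenium substitution of A3 with a silyl ketene acetal to give ester A4, followed by saponification.
Weak step 1, the radical oxygenation that creates C6: an acyclic tertiary radical would capture O2 without facial bias, so both C6 epimers would form and be carried on, to be separated only at A4.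
Weak step 2, the late C3–C2 bond formation on A3: axial attack on a peroxycarbenium ion under TiCl4 would have to set C3 cis to the C4 methyl on an epimer mixture, at the most valuable stage and on the peroxide itself.
Weak step 3, the run-up to A2: two auxiliaries would be installed and reduced off, followed by a monosulfonylation that must stop halfway and an alcohol-to-aldehyde redox change, none of which builds the ring.

**Retrosynthetic overview**
The 1,2-dioxane (O1–O2–C3–C4–C5–C6) is closed last at O1–C6 by 6-endo cycloperoxymercuration of a (3S)-hydroperoxide onto an (E)-C5=C6 trisubstituted alkene; a chair with the C4 methyl equatorial turns the alkene geometry into the quaternary C6 centre (CH3 axial, C7 equatorial).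
The C3–O2 bond comes from SN2 inversion of a C3 mesylate; the chain end comes from copper-catalysed sp3–sp3 coupling at C9–C10.
C3, the E alkene and the remote C8 methyl are all relayed from a sacrificial C5 carbinol: Evans–Tishchenko reduction (C5–OH sets C3–OH anti and keeps the propionate on C5–O), then Ireland–Claisen rearrangement (C5–O centre becomes the (E)-C5=C6 alkene and C8).
C4 and C5 come from one Evans aldol with methacrolein; C1 rides as a dioxolane and is oxidised at the end.
The design therefore avoids unbiased radical oxygenation at C6, carries no epimer mixture, forms no C–C bond on the peroxide and uses one auxiliary instead of two.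

Key step: step 10

Remark: atoms are numbered as in the target acid (C1 = CO2H, C3 and C6 = peroxide carbons, C8 = side-chain stereocentre); (1,3-dioxolan-2-ylmethyl)magnesium bromide is taken as its commercial THF solution.

Step 1
Reactants: 1 (S)-4-benzyl-3-propionyloxazolidin-2-one; 2 methacrolein (2-methylprop-2-enal)
Product: 3 (S)-4-benzyl-3-[(2S,3S)-3-hydroxy-2,4-dimethylpent-4-enoyl]oxazolidin-2-one
Conditions: Bu2BOTf, iPr2NEt, CH2Cl2, −78 °C; then 2, −78 to 0 °C; H2O2, MeOH, pH 7 buffer work-up
Reagents that add atoms: none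
Why: Evans syn-aldol: the Z-boron enolate of 1 adds to methacrolein through a Zimmerman–Traxler chair whose face is fixed by the (S)-benzyl group, which sets C4 (S) and, syn to it, the C5 carbinol (S) that is sacrificed later.

Step 2
Reactants: 3 (S)-4-benzyl-3-[(2S,3S)-3-hydroxy-2,4-dimethylpent-4-enoyl]oxazolidin-2-one
Product: 4 (2S,3S)-3-hydroxy-N-methoxy-N,2,4-trimethylpent-4-enamide
Conditions: MeNH(OMe)·HCl, AlMe3, THF/CH2Cl2, −20 to 0 °C
Reagents that add atoms: N,O-dimethylhydroxylamine hydrochloride, CNOC.Cl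
Why: Weinreb transamination: the aluminium amide opens the imide at the exocyclic carbonyl, assisted by the free β-hydroxyl as its aluminium alkoxide, without touching C4 or C5, and releases the auxiliary for recovery.

Step 3
Reactants: 4 (2S,3S)-3-hydroxy-N-methoxy-N,2,4-trimethylpent-4-enamide; 5 (1,3-dioxolan-2-ylmethyl)magnesium bromide
Product: 6 (3S,4S)-1-(1,3-dioxolan-2-yl)-4-hydroxy-3,5-dimethylhex-5-en-2-one
Conditions: 5 (3.5 equiv, 0.5 M in THF), THF, 0 °C to rt; aq. NH4Cl
Reagents that add atoms: none
Why: Ketone synthesis from a Weinreb amide: one equivalent of 5 deprotonates the hydroxyl, a second adds to the amide, and the chelated tetrahedral intermediate survives until work-up, so neither over-addition nor epimerisation at C4 should occur; the reagent brings C2 and C1, the latter masked as a dioxolane.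

Step 4
Reactants: 6 (3S,4S)-1-(1,3-dioxolan-2-yl)-4-hydroxy-3,5-dimethylhex-5-en-2-one
Product: 7 (3S,4R,5R)-6-(1,3-dioxolan-2-yl)-5-hydroxy-2,4-dimethylhex-1-en-3-yl propanoate
Conditions: EtCHO (6 equiv), SmI2 (0.3 equiv), THF, −10 °C
Reagents that add atoms: propanal, CCC=O
Why: Evans–Tishchenko reduction: the samarium-bound hemiacetal formed from the C5 hydroxyl and propanal delivers its hydride to the C3 ketone through a chair transition state, which should give the 1,3-anti C3 carbinol (anti to the C4 methyl) and leaves the propionate needed for the next step on the C5 oxygen only.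

Step 5
Reactants: 7 (3S,4R,5R)-6-(1,3-dioxolan-2-yl)-5-hydroxy-2,4-dimethylhex-1-en-3-yl propanoate
Product: 11 (2S,4E,6S,7R)-8-(1,3-dioxolan-2-yl)-2,4,6-trimethyloct-4-ene-1,7-diol, via trimethylsilyl ether 8 (not isolated), via (Z)-silyl ketene acetal 9 (not isolated), via rearranged silyl ester 10 (not isolated)
Conditions: (Me3Si)2NH, TMSCl (cat.), CH2Cl2, rt, evaporate; LiN(iPr)2, THF–DMPU, −78 °C, then TMSCl, −78 to 40 °C; LiAlH4 (excess), THF, 0 °C; K2CO3, MeOH work-up
Reagents that add atoms: none
Why: Ireland–Claisen rearrangement: after transient silylation of the C3 hydroxyl (to prevent acyl migration), LiN(iPr)2 in THF–DMPU should give mainly the (Z)-silyl ketene acetal 9, whose [3,3] shift through a chair with the C4 branch equatorial forms C7–C8 and transfers the C5 configuration to the (E)-C5=C6 alkene and to the new C8 methyl centre (2S in 11); LiAlH4 then reduces the crude silyl ester 10 to the C9 alcohol and methanolic K2CO3 removes the silyl ether.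

Step 6
Reactants: 11 (2S,4E,6S,7R)-8-(1,3-dioxolan-2-yl)-2,4,6-trimethyloct-4-ene-1,7-diol
Product: 12 (2S,4E,6S,7R)-8-(1,3-dioxolan-2-yl)-7-hydroxy-2,4,6-trimethyloct-4-en-1-yl 4-methylbenzenesulfonate
Conditions: TsCl (1.1 equiv), Et3N, DMAP (cat.), CH2Cl2, 0 °C
Reagents that add atoms: 4-methylbenzenesulfonyl chloride, Cc1ccc(cc1)S(Cl)(=O)=O
Why: Selective sulfonylation: the primary C9 hydroxyl should react well ahead of the secondary C3 hydroxyl, which is flanked by the C4 methyl branch.

Step 7
Reactants: 12 (2S,4E,6S,7R)-8-(1,3-dioxolan-2-yl)-7-hydroxy-2,4,6-trimethyloct-4-en-1-yl 4-methylbenzenesulfonate; 13 (7-bromoheptyl)benzene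
Product: 15 (2R,3S,4E,7R)-1-(1,3-dioxolan-2-yl)-3,5,7-trimethyl-15-phenylpentadec-4-en-2-ol, via (7-phenylheptyl)magnesium bromide 14 (not isolated)
Conditions: 13, Mg, THF, 40 °C; then 12, Li2CuCl4 (5 mol %), THF, −30 °C to rt (3 equiv of 14)
Reagents that add atoms: none
Why: Copper-catalysed Grignard cross-coupling of a primary tosylate (Kochi type) forms C9–C10 by sp3–sp3 coupling, the first equivalent of 14 masking the C3 hydroxyl as its magnesium alkoxide; no stereocentre is touched and C8 only changes its descriptor to R.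

Step 8
Reactants: 15 (2R,3S,4E,7R)-1-(1,3-dioxolan-2-yl)-3,5,7-trimethyl-15-phenylpentadec-4-en-2-ol
Product: 16 (2R,3S,4E,7R)-1-(1,3-dioxolan-2-yl)-3,5,7-trimethyl-15-phenylpentadec-4-en-2-yl methanesulfonate
Conditions: MsCl, Et3N, CH2Cl2, −10 °C
Reagents that add atoms: methanesulfonyl chloride, CS(Cl)(=O)=O
Why: Mesylation activates the C3 hydroxyl with retention, since only the O–H bond reacts.

Step 9
Reactants: 16 (2R,3S,4E,7R)-1-(1,3-dioxolan-2-yl)-3,5,7-trimethyl-15-phenylpentadec-4-en-2-yl methanesulfonate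
Product: 17 2-[(2S,3S,4E,7R)-2-hydroperoxy-3,5,7-trimethyl-15-phenylpentadec-4-en-1-yl]-1,3-dioxolane
Conditions: 50% aq. H2O2 (30 equiv), KOH (4 equiv), MeOH/THF, 0 °C to rt
Reagents that add atoms: hydrogen peroxide, OO
Why: SN2 displacement of a secondary mesylate by hydroperoxide anion, a weakly basic α-effect nucleophile kept dominant by the large excess of H2O2, should invert C3 and give the secondary hydroperoxide syn to the C4 methyl; the low basicity and temperature are meant to hold back elimination towards the conjugated diene.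

Step 10
Reactants: 17 2-[(2S,3S,4E,7R)-2-hydroperoxy-3,5,7-trimethyl-15-phenylpentadec-4-en-1-yl]-1,3-dioxolane
Product: 19 2-{[(3S,4S,6R)-4,6-dimethyl-6-[(2R)-2-methyl-10-phenyldecyl]-1,2-dioxan-3-yl]methyl}-1,3-dioxolane, via organomercurial acetate 18 (not isolated)
Conditions: Hg(OAc)2 (1.1 equiv), CH2Cl2, 0 °C to rt; then NaBH4, 2 M NaOH, 0 °C
Reagents that add atoms: none
Why: Electrophilic cycloperoxymercuration: Hg(OAc)2 forms a mercurinium ion on the C5=C6 alkene, the terminal oxygen of the C3 hydroperoxide opens it anti at the tertiary carbon C6 to give organomercurial 18, and NaBH4 in base replaces the C5–Hg bond by C5–H. The closest known reaction type is the intramolecular peroxymercuration of unsaturated hydroperoxides followed by borohydride demercuration, including its endo mode for alkenes that are more substituted at the distal carbon. The 1,2-dioxane closes 6-endo-trig by forming O1–C6, preferred over 5-exo closure at C5 because the unsymmetrical mercurinium ion carries its positive charge on the trisubstituted carbon (Markovnikov opening). C6 is the only stereocentre that remains from this step: anti addition to the E alkene places C7 equatorial and the C6 methyl axial in the chair transition state, and the chair that keeps the C4 methyl equatorial (the other would force a 1,3-diaxial CH3/CH3 contact) puts C7 cis to the C4 methyl, i.e. 6R, with the C3 side chain axial and cis to both. The step needs regioselectivity (6-endo) and facial selectivity, secured by the substitution pattern of the alkene and by the C4 stereocentre together with the fixed E geometry; the transient C5–Hg centre is erased on demercuration, during which the endocyclic O–O bond is poorly aligned for attack by the C5 radical.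

Step 11
Reactants: 19 2-{[(3S,4S,6R)-4,6-dimethyl-6-[(2R)-2-methyl-10-phenyldecyl]-1,2-dioxan-3-yl]methyl}-1,3-dioxolane
Product: 20 2-[(3S,4S,6R)-4,6-dimethyl-6-[(2R)-2-methyl-10-phenyldecyl]-1,2-dioxan-3-yl]acetic acid
Conditions: CrO3, H2SO4, H2O/acetone (Jones reagent), 0 °C to rt
Reagents that add atoms: water, O
Why: Jones oxidation: the aqueous acid hydrolyses the dioxolane and hexavalent chromium oxidises the aldehyde hydrate directly to the carboxylic acid, while the dialkyl peroxide, which is inert to chromic acid and should tolerate cold dilute acid, and all four stereocentres remain untouched.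

**Compound list**
1 | (S)-4-benzyl-3-propionyloxazolidin-2-one | CCC(=O)N1[C@@H](Cc2ccccc2)COC1=O | starting material
2 | methacrolein (2-methylprop-2-enal) | CC(=C)C=O | starting material
3 | (S)-4-benzyl-3-[(2S,3S)-3-hydroxy-2,4-dimethylpent-4-enoyl]oxazolidin-2-one | C=C(C)[C@@H](O)[C@H](C)C(=O)N1[C@@H](Cc2ccccc2)COC1=O | intermediate
4 | (2S,3S)-3-hydroxy-N-methoxy-N,2,4-trimethylpent-4-enamide | C=C(C)[C@@H](O)[C@H](C)C(=O)N(C)OC | intermediate
5 | (1,3-dioxolan-2-ylmethyl)magnesium bromide | Br[Mg]CC1OCCO1 | starting material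
6 | (3S,4S)-1-(1,3-dioxolan-2-yl)-4-hydroxy-3,5-dimethylhex-5-en-2-one | C=C(C)[C@@H](O)[C@H](C)C(=O)CC1OCCO1 | intermediate
7 | (3S,4R,5R)-6-(1,3-dioxolan-2-yl)-5-hydroxy-2,4-dimethylhex-1-en-3-yl propanoate | C=C(C)[C@@H](OC(=O)CC)[C@H](C)[C@H](O)CC1OCCO1 | intermediate
8 | (3S,4S,5R)-6-(1,3-dioxolan-2-yl)-2,4-dimethyl-5-[(trimethylsilyl)oxy]hex-1-en-3-yl propanoate | C=C(C)[C@@H](OC(=O)CC)[C@H](C)[C@H](O[Si](C)(C)C)CC1OCCO1 | intermediate
9 | (Z)-1-{[(3S,4S,5R)-6-(1,3-dioxolan-2-yl)-2,4-dimethyl-5-[(trimethylsilyl)oxy]hex-1-en-3-yl]oxy}-1-[(trimethylsilyl)oxy]prop-1-ene | C/C=C(\O[Si](C)(C)C)O[C@H](C(C)=C)[C@H](C)[C@H](O[Si](C)(C)C)CC1OCCO1 | intermediate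
10 | trimethylsilyl (2S,4E,6S,7R)-8-(1,3-dioxolan-2-yl)-2,4,6-trimethyl-7-[(trimethylsilyl)oxy]oct-4-enoate | C[C@H](C(=O)O[Si](C)(C)C)C/C(C)=C/[C@H](C)[C@H](O[Si](C)(C)C)CC1OCCO1 | intermediate
11 | (2S,4E,6S,7R)-8-(1,3-dioxolan-2-yl)-2,4,6-trimethyloct-4-ene-1,7-diol | C[C@H](CO)C/C(C)=C/[C@H](C)[C@H](O)CC1OCCO1 | intermediate
12 | (2S,4E,6S,7R)-8-(1,3-dioxolan-2-yl)-7-hydroxy-2,4,6-trimethyloct-4-en-1-yl 4-methylbenzenesulfonate | C[C@H](COS(=O)(=O)c1ccc(C)cc1)C/C(C)=C/[C@H](C)[C@H](O)CC1OCCO1 | intermediate
13 | (7-bromoheptyl)benzene | BrCCCCCCCc1ccccc1 | starting material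
14 | (7-phenylheptyl)magnesium bromide | Br[Mg]CCCCCCCc1ccccc1 | intermediate
15 | (2R,3S,4E,7R)-1-(1,3-dioxolan-2-yl)-3,5,7-trimethyl-15-phenylpentadec-4-en-2-ol | C[C@H](CCCCCCCCc1ccccc1)C/C(C)=C/[C@H](C)[C@H](O)CC1OCCO1 | intermediate
16 | (2R,3S,4E,7R)-1-(1,3-dioxolan-2-yl)-3,5,7-trimethyl-15-phenylpentadec-4-en-2-yl methanesulfonate | C[C@H](CCCCCCCCc1ccccc1)C/C(C)=C/[C@H](C)[C@H](OS(C)(=O)=O)CC1OCCO1 | intermediate
17 | 2-[(2S,3S,4E,7R)-2-hydroperoxy-3,5,7-trimethyl-15-phenylpentadec-4-en-1-yl]-1,3-dioxolane | C[C@H](CCCCCCCCc1ccccc1)C/C(C)=C/[C@H](C)[C@@H](OO)CC1OCCO1 | intermediate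
18 | acetoxy{(3S,4R,5S,6R)-3-(1,3-dioxolan-2-ylmethyl)-4,6-dimethyl-6-[(2R)-2-methyl-10-phenyldecyl]-1,2-dioxan-5-yl}mercury | C[C@H](CCCCCCCCc1ccccc1)C[C@]1(C)[C@@H]([Hg]OC(C)=O)[C@H](C)[C@H](CC2OCCO2)OO1 | intermediate
19 | 2-{[(3S,4S,6R)-4,6-dimethyl-6-[(2R)-2-methyl-10-phenyldecyl]-1,2-dioxan-3-yl]methyl}-1,3-dioxolane | C[C@H](CCCCCCCCc1ccccc1)C[C@]1(C)C[C@H](C)[C@H](CC2OCCO2)OO1 | intermediate
20 | 2-[(3S,4S,6R)-4,6-dimethyl-6-[(2R)-2-methyl-10-phenyldecyl]-1,2-dioxan-3-yl]acetic acid | C[C@H](CCCCCCCCc1ccccc1)C[C@]1(C)C[C@H](C)[C@H](CC(=O)O)OO1 | target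

**Count and risks**
Total step count: 11. Longest linear sequence: 11 steps (1 to 20); Grignard reagent 14 is made in the flask within step 7.

Steps most likely to fail:

1. Step 9. Substitution at the β-branched secondary carbon may be slow, and elimination towards the conjugated C3=C4–C5=C6 diene may take over. The fallback sets out from mesylate 16 and reverses the order of the two C–O bonds. Cobalt-catalysed hydroperoxysilylation of the trisubstituted alkene (Co(thd)2 [cobalt bis(2,2,6,6-tetramethylheptane-3,5-dionate)], O2, Et3SiH, Isayama–Mukaiyama) would give the triethylsilyl peroxide mesylate F1 as both C6 epimers. TBAF in THF would then free the tertiary peroxide anion, which displaces the mesylate intramolecularly (6-exo-tet, inversion at C3). This would give 19 together with its C6 epimer F2, to be separated by chromatography; the route is rejoined at 19, at the price of the C6 control.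

2. Step 10. Acetate capture or 5-exo closure may compete with the 6-endo closure, and the ring may be lost through the β-peroxy alkyl radical during borohydride demercuration. The fallback sets out from hydroperoxide 17 and closes the ring through a halonium ion instead. N-iodosuccinimide in CH2Cl2 at 0 °C would give the 5-iodo-1,2-dioxane F3 by the same anti, Markovnikov opening. A tin hydride radical chain (Bu3SnH, Et3B, air, toluene, 0 °C) would then remove the iodine at high hydride concentration and give 19.

3. Step 5. Control of the ketene acetal geometry may be incomplete, which leaks into the remote C8 epimer that is hard to separate, and the acyl group may migrate if silylation of the C3 hydroxyl is not complete. The fallback sets out from ketone 6 and exchanges the roles of the two carbon substituents of C8, so that the better controlled (E)-ketene acetal is the one needed. Evans–Tishchenko reduction of 6 with 10-phenyldecanal F4 (from commercial 10-phenyldecan-1-ol by TEMPO/PhI(OAc)2 oxidation) would give the 10-phenyldecanoate F5. Silylation, enolisation with LiN(iPr)2 in THF without DMPU, Ireland–Claisen rearrangement and LiAlH4 reduction would give the diol F6, in which the former carboxyl carbon is the future C8 methyl. Selective tosylation would give the tosylate F7, and LiEt3BH reduction would rejoin the route at alcohol 15.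

**Further compounds**
F1 | step 9 | (2R,3S,7R)-1-(1,3-dioxolan-2-yl)-3,5,7-trimethyl-15-phenyl-5-[(triethylsilyl)peroxy]pentadecan-2-yl methanesulfonate (both C5 epimers) | C[C@H](CCCCCCCCc1ccccc1)CC(C)(OO[Si](CC)(CC)CC)C[C@H](C)[C@H](OS(C)(=O)=O)CC1OCCO1
F2 | step 9 | 2-{[(3S,4S,6S)-4,6-dimethyl-6-[(2R)-2-methyl-10-phenyldecyl]-1,2-dioxan-3-yl]methyl}-1,3-dioxolane | C[C@H](CCCCCCCCc1ccccc1)C[C@@]1(C)C[C@H](C)[C@H](CC2OCCO2)OO1
F3 | step 10 | 2-{[(3S,4R,5S,6R)-5-iodo-4,6-dimethyl-6-[(2R)-2-methyl-10-phenyldecyl]-1,2-dioxan-3-yl]methyl}-1,3-dioxolane | C[C@H](CCCCCCCCc1ccccc1)C[C@]1(C)[C@@H](I)[C@H](C)[C@H](CC2OCCO2)OO1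
F4 | step 5 | 10-phenyldecanal | O=CCCCCCCCCCc1ccccc1
F5 | step 5 | (3S,4R,5R)-6-(1,3-dioxolan-2-yl)-5-hydroxy-2,4-dimethylhex-1-en-3-yl 10-phenyldecanoate | C=C(C)[C@@H](OC(=O)CCCCCCCCCc1ccccc1)[C@H](C)[C@H](O)CC1OCCO1
F6 | step 5 | (2R,4E,6S,7R)-8-(1,3-dioxolan-2-yl)-4,6-dimethyl-2-(8-phenyloctyl)oct-4-ene-1,7-diol | OC[C@H](CCCCCCCCc1ccccc1)C/C(C)=C/[C@H](C)[C@H](O)CC1OCCO1
F7 | step 5 | (2R,4E,6S,7R)-8-(1,3-dioxolan-2-yl)-7-hydroxy-4,6-dimethyl-2-(8-phenyloctyl)oct-4-en-1-yl 4-methylbenzenesulfonate | Cc1ccc(cc1)S(=O)(=O)OC[C@H](CCCCCCCCc1ccccc1)C/C(C)=C/[C@H](C)[C@H](O)CC1OCCO1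
A1 | direct plan | (2S,6S)-2,6-dimethyl-4-methylideneheptane-1,7-diol | C=C(C[C@H](C)CO)C[C@H](C)CO
A2 | direct plan | (2S,6R)-2,6-dimethyl-4-methylidene-14-phenyltetradecan-1-ol | C=C(C[C@H](C)CO)C[C@H](C)CCCCCCCCc1ccccc1
A3 | direct plan | (4S,6RS)-3-methoxy-4,6-dimethyl-6-[(2R)-2-methyl-10-phenyldecyl]-1,2-dioxane | C[C@H](CCCCCCCCc1ccccc1)CC1(C)C[C@H](C)C(OC)OO1
A4 | direct plan | methyl 2-[(3S,4S,6R)-4,6-dimethyl-6-[(2R)-2-methyl-10-phenyldecyl]-1,2-dioxan-3-yl]acetate | C[C@H](CCCCCCCCc1ccccc1)C[C@]1(C)C[C@H](C)[C@H](CC(=O)OC)OO1
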